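**Plan**

- Retrosynthesis: the primary ester C–O bond is cut first (acylation). The C4–O bond is then traced back to a C4–CHO bond (Baeyer–Villiger logic). The ring bonds C2–C3 and C4–C5 are cut together, and last the Z-alkene (Wittig).
- Enabling feature: in the ring O1–C2(aryl)–C3(CH2O)–C4(OH)–C5, the O1–C2(aryl) unit is an aldehyde acetal carbon sitting on the primary oxygen of a 1,2-diol. C3–C4 is a former alkene, and C4 can carry formyl as a latent hydroxyl.
- Forward: a Z-selective Wittig reaction joins a two-carbon silyloxy ylide to (R)-glyceraldehyde acetonide, and the acetonide is exchanged for the 3,4-dimethoxybenzylidene acetal. SnCl4 then builds the only ring (the tetrahydrofuran) and both skeletal bonds in one step.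
- End game: CHO → COCH3 → OAc → OH at C4, desilylation, and acylation of the primary hydroxyl.
- Stereochemistry: the (S)-carbinol carbon from (R)-glyceraldehyde acetonide and the Z-alkene select one chair, which sets C2, C3 and C4 all-cis before the carbinol centre is consumed. The Baeyer–Villiger shift retains C4.

Key step: step 6

Assumption: all tetrahydrofurans are numbered as in the target (O1, C2 aryl, C3, C4, C5), and (R)-glyceraldehyde acetonide is taken as the commercial reagent, freshly distilled before use.

**Step 1**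
Reactants: 1 2-bromoethanol
Product: 2 tert-butyl(2-bromoethoxy)diphenylsilane
Conditions: TBDPSCl, imidazole, CH2Cl2, 0 °C → rt
Reagents that add atoms: tert-butyl(chloro)diphenylsilane (TBDPSCl), CC(C)(C)[Si](Cl)(c1ccccc1)c1ccccc1
Why: Imidazole-promoted silylation of a primary alcohol is fast and leaves the primary bromide untouched; the tert-butyldiphenylsilyl ether is chosen because it must later survive aqueous acid and SnCl4.

**Step 2**
Reactants: 2 tert-butyl(2-bromoethoxy)diphenylsilane
Product: 3 [2-(tert-butyldiphenylsilyloxy)ethyl]triphenylphosphonium bromide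
Conditions: PPh3, toluene, 110 °C
Reagents that add atoms: triphenylphosphine, c1ccc(cc1)P(c1ccccc1)c1ccccc1
Why: SN2 quaternization of triphenylphosphine by a primary bromide (Wittig salt formation) is reliable on heating, and the robust silyl ether is not cleaved by the bromide counter-ion.

**Step 3**
Reactants: 3 [2-(tert-butyldiphenylsilyloxy)ethyl]triphenylphosphonium bromide; 4 (R)-2,2-dimethyl-1,3-dioxolane-4-carbaldehyde
Product: 6 (4S)-4-[(Z)-3-(tert-butyldiphenylsilyloxy)prop-1-enyl]-2,2-dimethyl-1,3-dioxolane, via phosphonium ylide 5 (not isolated)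
Conditions: KN(SiMe3)2, THF, −78 °C; then 4, −78 → 0 °C
Reagents that add atoms: none
Why: Wittig olefination with a non-stabilized ylide under salt-free, low-temperature conditions should give the Z-alkene through the kinetically preferred cis-oxaphosphetane, and the α-alkoxy aldehyde is consumed faster than it can epimerize, so the dioxolane stereocentre is carried over unchanged.

**Step 4**
Reactants: 6 (4S)-4-[(Z)-3-(tert-butyldiphenylsilyloxy)prop-1-enyl]-2,2-dimethyl-1,3-dioxolane
Product: 7 (2S,3Z)-5-(tert-butyldiphenylsilyloxy)pent-3-ene-1,2-diol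
Conditions: AcOH/H2O/THF (3:1:1), 45 °C
Reagents that add atoms: none
Why: Acid-catalysed acetal hydrolysis removes the isopropylidene group under conditions that a tert-butyldiphenylsilyl ether and the Z-allylic system tolerate, and no bond to the stereocentre is broken.

**Step 5**
Reactants: 7 (2S,3Z)-5-(tert-butyldiphenylsilyloxy)pent-3-ene-1,2-diol; 8 3,4-dimethoxybenzaldehyde
Product: 9 (4S)-4-[(Z)-3-(tert-butyldiphenylsilyloxy)prop-1-enyl]-2-(3,4-dimethoxyphenyl)-1,3-dioxolane (both epimers at the acetal carbon)
Conditions: PPTS (cat.), benzene, reflux, Dean–Stark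
Reagents that add atoms: none
Why: Acid-catalysed acetalization of a 1,2-diol with an aromatic aldehyde under azeotropic water removal gives the 1,3-dioxolane, and both acetal epimers are usable because the acetal carbon becomes trigonal in the next step.

**Step 6**
Reactants: 9 (4S)-4-[(Z)-3-(tert-butyldiphenylsilyloxy)prop-1-enyl]-2-(3,4-dimethoxyphenyl)-1,3-dioxolane
Product: 12 (2R,3R,4R)-3-[(tert-butyldiphenylsilyloxy)methyl]-2-(3,4-dimethoxyphenyl)tetrahydrofuran-4-carbaldehyde (all-cis), via oxocarbenium tin alkoxide 10 (not isolated), via tetrahydropyran-4-yl cation 11 (not isolated)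
Conditions: SnCl4 (2.5 equiv), CH2Cl2, −78 → −30 °C; cold aq NaHCO3
Reagents that add atoms: none
Why: SnCl4 binds the allylic acetal oxygen and opens the dioxolane to the (E)-oxocarbenium ion 10 on the primary oxygen (the only regioisomer that can reach the alkene through a six-membered array), the terminus of the Z-alkene attacks its carbon in a chair 6-endo-trig Prins closure (C2–C3 bond) to give cation 11, and a suprafacial 1,2-shift of the ring CH2 from the stannyloxy carbon to the cationic carbon (pinacol rearrangement) forms the C4–C5 bond, contracts the six-membered ring to the tetrahydrofuran and releases the carbinol carbon as the formyl group. The closest known reaction type is the Lewis-acid-promoted Prins cyclization–pinacol rearrangement of 4-alkenyl-1,3-dioxolanes (acetals of allylic diols) to 3-acyl- and 3-formyltetrahydrofurans. C2 is set by the E geometry of the oxocarbenium ion (aryl equatorial), C3 by the Z geometry of the alkene (silyloxymethyl axial, hence cis to aryl), and C4 by delivery of the migrating CH2 to the face of the cation on which it already lies, which leaves formyl cis to both neighbours. The absolute sense comes from the (S)-carbinol carbon, because only the chair with the carbinol hydrogen axial avoids a 1,3-diaxial (allylic 1,3) clash between the stannyloxy group and the axial silyloxymethyl group, and this chair leads to the (2R,3R,4R) aldehyde. The step needs kinetic control, since the electron-rich aryl and the allylic silyloxy group slow the Prins closure while the product can epimerize at benzylic C2 (ionization) or at C4 (enolization); low temperature, enough SnCl4 to saturate the dimethoxyarene and a cold basic quench are meant to secure it.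

**Step 7**
Reactants: 12 (2R,3R,4R)-3-[(tert-butyldiphenylsilyloxy)methyl]-2-(3,4-dimethoxyphenyl)tetrahydrofuran-4-carbaldehyde
Product: 13 1-[(2R,3R,4R)-3-[(tert-butyldiphenylsilyloxy)methyl]-2-(3,4-dimethoxyphenyl)tetrahydrofuran-4-yl]ethanol (both carbinol epimers)
Conditions: MeMgBr, THF, −78 °C; aq NH4Cl
Reagents that add atoms: methylmagnesium bromide, C[Mg]Br
Why: Grignard addition to the freshly prepared aldehyde at −78 °C is much faster than enolization, so C4 should keep its configuration, and the new carbinol centre may form as a mixture because it is oxidized in the next step.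

**Step 8**
Reactants: 13 1-[(2R,3R,4R)-3-[(tert-butyldiphenylsilyloxy)methyl]-2-(3,4-dimethoxyphenyl)tetrahydrofuran-4-yl]ethanol
Product: 14 1-[(2R,3R,4R)-3-[(tert-butyldiphenylsilyloxy)methyl]-2-(3,4-dimethoxyphenyl)tetrahydrofuran-4-yl]ethanone
Conditions: Dess–Martin periodinane, NaHCO3, CH2Cl2, 0 °C → rt
Reagents that add atoms: none
Why: Dess–Martin oxidation of a secondary alcohol under bicarbonate buffering is fast and essentially neutral, which protects the epimerizable C4 centre next to the new ketone.

**Step 9**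
Reactants: 14 1-[(2R,3R,4R)-3-[(tert-butyldiphenylsilyloxy)methyl]-2-(3,4-dimethoxyphenyl)tetrahydrofuran-4-yl]ethanone
Product: 15 (2R,3R,4R)-3-[(tert-butyldiphenylsilyloxy)methyl]-2-(3,4-dimethoxyphenyl)tetrahydrofuran-4-yl acetate
Conditions: mCPBA, NaHCO3, CH2Cl2, rt
Reagents that add atoms: 3-chloroperbenzoic acid (mCPBA), OOC(=O)c1cccc(Cl)c1
Why: In the Baeyer–Villiger oxidation the secondary ring carbon C4 migrates from the Criegee intermediate in preference to methyl and with retention of configuration, so acetyl is replaced by acetoxy on the same face, while the buffer protects the benzylic ether.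

**Step 10**
Reactants: 15 (2R,3R,4R)-3-[(tert-butyldiphenylsilyloxy)methyl]-2-(3,4-dimethoxyphenyl)tetrahydrofuran-4-yl acetate
Product: 17 (2R,3S,4R)-2-(3,4-dimethoxyphenyl)-3-(hydroxymethyl)tetrahydrofuran-4-ol, via silyl ether alcohol 16 (not isolated)
Conditions: K2CO3 (cat.), MeOH, 0 °C → rt; evaporate; then Bu4NF, THF, rt; aq NH4Cl
Reagents that add atoms: none
Why: Base-catalysed transesterification with methanol removes the acetate without touching the silyl ether, and fluoride then cleaves the Si–O bond (driven by the strong Si–F bond); neither operation touches a stereocentre.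

**Step 11**
Reactants: 17 (2R,3S,4R)-2-(3,4-dimethoxyphenyl)-3-(hydroxymethyl)tetrahydrofuran-4-ol; 18 3,4-dimethoxybenzoyl chloride
Product: 19 [(2R,3S,4R)-2-(3,4-dimethoxyphenyl)-4-hydroxytetrahydrofuran-3-yl]methyl 3,4-dimethoxybenzoate
Conditions: 18 (1.05 equiv), pyridine, CH2Cl2, −20 → 0 °C
Reagents that add atoms: none
Why: Chemoselective acylation (nucleophilic acyl substitution) with one equivalent of acid chloride at low temperature should go to the primary hydroxyl, because the secondary C4 hydroxyl is flanked by the cis C3 substituent and reacts much more slowly.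

**Compound list**

1 | 2-bromoethanol | OCCBr | starting material
2 | tert-butyl(2-bromoethoxy)diphenylsilane | CC(C)(C)[Si](OCCBr)(c1ccccc1)c1ccccc1 | intermediate
3 | [2-(tert-butyldiphenylsilyloxy)ethyl]triphenylphosphonium bromide | CC(C)(C)[Si](OCC[P+](c1ccccc1)(c1ccccc1)c1ccccc1)(c1ccccc1)c1ccccc1.[Br-] | intermediate
4 | (R)-2,2-dimethyl-1,3-dioxolane-4-carbaldehyde ((R)-glyceraldehyde acetonide) | CC1(C)OC[C@H](C=O)O1 | starting material
5 | [2-(tert-butyldiphenylsilyloxy)ethylidene]triphenylphosphorane (ylide formed in the flask, not isolated) | CC(C)(C)[Si](OCC=P(c1ccccc1)(c1ccccc1)c1ccccc1)(c1ccccc1)c1ccccc1 | intermediate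
6 | (4S)-4-[(Z)-3-(tert-butyldiphenylsilyloxy)prop-1-enyl]-2,2-dimethyl-1,3-dioxolane | CC1(C)OC[C@H](/C=C\CO[Si](c2ccccc2)(c2ccccc2)C(C)(C)C)O1 | intermediate
7 | (2S,3Z)-5-(tert-butyldiphenylsilyloxy)pent-3-ene-1,2-diol | OC[C@@H](O)/C=C\CO[Si](c1ccccc1)(c1ccccc1)C(C)(C)C | intermediate
8 | 3,4-dimethoxybenzaldehyde | COc1ccc(C=O)cc1OC | starting material
9 | (4S)-4-[(Z)-3-(tert-butyldiphenylsilyloxy)prop-1-enyl]-2-(3,4-dimethoxyphenyl)-1,3-dioxolane (acetal epimers) | COc1ccc(C2OC[C@H](/C=C\CO[Si](c3ccccc3)(c3ccccc3)C(C)(C)C)O2)cc1OC | intermediate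
10 | (E)-oxocarbenium ion on the primary oxygen with the (S)-allylic oxygen bound to SnCl4 (ring-opened acetal, not isolated) | COc1ccc(/C=[O+]/C[C@@H](O[Sn-](Cl)(Cl)(Cl)Cl)/C=C\CO[Si](c2ccccc2)(c2ccccc2)C(C)(C)C)cc1OC | intermediate
11 | 2-(3,4-dimethoxyphenyl)-3-[(tert-butyldiphenylsilyloxy)methyl]-5-(tetrachlorostannyloxy)tetrahydropyran-4-yl cation, chair with aryl equatorial, C3 substituent axial (cis to aryl) and C5 oxygen equatorial (not isolated) | COc1ccc([C@@H]2OC[C@@H](O[Sn-](Cl)(Cl)(Cl)Cl)[CH+][C@@H]2CO[Si](c3ccccc3)(c3ccccc3)C(C)(C)C)cc1OC | intermediate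
12 | (2R,3R,4R)-3-[(tert-butyldiphenylsilyloxy)methyl]-2-(3,4-dimethoxyphenyl)tetrahydrofuran-4-carbaldehyde (all-cis) | CC(C)(C)[Si](c1ccccc1)(c1ccccc1)OC[C@H]2[C@@H](C=O)CO[C@H]2c3ccc(OC)c(OC)c3 | intermediate
13 | 1-[(2R,3R,4R)-3-[(tert-butyldiphenylsilyloxy)methyl]-2-(3,4-dimethoxyphenyl)tetrahydrofuran-4-yl]ethanol (carbinol epimers) | CC(C)(C)[Si](c1ccccc1)(c1ccccc1)OC[C@H]2[C@@H](C(C)O)CO[C@H]2c3ccc(OC)c(OC)c3 | intermediate
14 | 1-[(2R,3R,4R)-3-[(tert-butyldiphenylsilyloxy)methyl]-2-(3,4-dimethoxyphenyl)tetrahydrofuran-4-yl]ethanone | CC(C)(C)[Si](c1ccccc1)(c1ccccc1)OC[C@H]2[C@@H](C(C)=O)CO[C@H]2c3ccc(OC)c(OC)c3 | intermediate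
15 | (2R,3R,4R)-3-[(tert-butyldiphenylsilyloxy)methyl]-2-(3,4-dimethoxyphenyl)tetrahydrofuran-4-yl acetate | CC(C)(C)[Si](c1ccccc1)(c1ccccc1)OC[C@H]2[C@@H](OC(C)=O)CO[C@H]2c3ccc(OC)c(OC)c3 | intermediate
16 | (2R,3S,4R)-3-[(tert-butyldiphenylsilyloxy)methyl]-2-(3,4-dimethoxyphenyl)tetrahydrofuran-4-ol (formed in the flask, not isolated) | CC(C)(C)[Si](c1ccccc1)(c1ccccc1)OC[C@H]2[C@@H](O)CO[C@H]2c3ccc(OC)c(OC)c3 | intermediate
17 | (2R,3S,4R)-2-(3,4-dimethoxyphenyl)-3-(hydroxymethyl)tetrahydrofuran-4-ol | OC[C@H]1[C@@H](O)CO[C@H]1c1ccc(OC)c(OC)c1 | intermediate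
18 | 3,4-dimethoxybenzoyl chloride | COc1ccc(C(Cl)=O)cc1OC | starting material
19 | [(2R,3S,4R)-2-(3,4-dimethoxyphenyl)-4-hydroxytetrahydrofuran-3-yl]methyl 3,4-dimethoxybenzoate | COc1ccc(C(=O)OC[C@H]2[C@@H](O)CO[C@H]2c2ccc(OC)c(OC)c2)cc1OC | target

**Step count and risks**

Total step count: 11 (step 10 is a two-stage one-pot operation).
Longest linear sequence: 11 steps, from 2-bromoethanol 1 to 19 (9 steps from aldehyde 4).

The three steps most likely to fail:

**Step 6 (Prins–pinacol cascade).** The Prins closure may be too slow, because the oxocarbenium ion is stabilized by the dimethoxyphenyl group and the alkene is deactivated by the allylic silyloxy group. The Lewis acid would then have time to ionize the benzylic C–O bond reversibly (loss of the cis C2 configuration), enolize the aldehyde at C4, or let the unfavourable chair compete.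

The fallback sets out from diol 7 and generates the same cation from an open-chain precursor that ionizes far more easily than a dioxolane:
- The primary hydroxyl of 7 is acylated with 18 (pyridine, CH2Cl2, −20 °C) to give (2S,3Z)-5-(tert-butyldiphenylsilyloxy)-2-hydroxypent-3-enyl 3,4-dimethoxybenzoate F1.
- The secondary hydroxyl is silylated (Et3SiCl, imidazole) to give (2S,3Z)-5-(tert-butyldiphenylsilyloxy)-2-(triethylsilyloxy)pent-3-enyl 3,4-dimethoxybenzoate F2.
- Reductive acetylation of the ester (i-Bu2AlH, CH2Cl2, −78 °C; then Ac2O, pyridine, DMAP) gives the α-acetoxy ether (3,4-dimethoxyphenyl)[(2S,3Z)-5-(tert-butyldiphenylsilyloxy)-2-(triethylsilyloxy)pent-3-enyloxy]methyl acetate F3.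
- F3 is ionized at −78 °C with BF3·OEt2 or a little SnCl4. The acetate leaves, the oxocarbenium ion forms on the primary oxygen, and the same chair Prins closure follows. The pinacol shift is now terminated by loss of the triethylsilyl group.

This fallback comes back to the route at aldehyde 12.

**Step 9 (Baeyer–Villiger oxidation).** The peracid may attack the electron-rich dimethoxyarene, and migration of the β-oxygenated secondary carbon may be slow, giving the ketone time to epimerize at C4.

The fallback sets out from aldehyde 12, bypasses steps 7–9, and resets C4 by reduction instead of retention: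
- 12 is converted (TBSOTf, Et3N, CH2Cl2, 0 °C) into the enol silyl ether (2R,3R)-4-[(tert-butyldimethylsilyloxy)methylidene]-3-[(tert-butyldiphenylsilyloxy)methyl]-2-(3,4-dimethoxyphenyl)tetrahydrofuran F4.
- Ozonolysis titrated to the end point (O3, CH2Cl2/MeOH, −78 °C, Sudan Red 7B indicator; then Me2S) cleaves the enol double bond to give (2R,3R)-3-[(tert-butyldiphenylsilyloxy)methyl]-2-(3,4-dimethoxyphenyl)tetrahydrofuran-4-one F5. This ketone is kept cold and used at once to avoid epimerization or β-elimination at C3.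
- LiBH(s-Bu)3 (THF, −78 °C) should deliver hydride to the face opposite the neighbouring C3 substituent and the aryl group, giving the all-cis alcohol.

This fallback comes back to the route at 16, which is desilylated with Bu4NF as in the second stage of step 10.

**Step 11 (selective acylation).** Site selectivity may be lost (acylation at O4 or double acylation), and the acyl group may migrate between the cis-1,3-related oxygens.

The fallback sets out from acetate 15 and keeps O4 blocked until the ester is in place:
- HF·pyridine (THF/pyridine, 0 °C) removes the silyl group to give (2R,3R,4R)-2-(3,4-dimethoxyphenyl)-3-(hydroxymethyl)tetrahydrofuran-4-yl acetate F6.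
- The only free hydroxyl is acylated with 18 (Et3N, DMAP, CH2Cl2) to give [(2R,3R,4R)-4-acetoxy-2-(3,4-dimethoxyphenyl)tetrahydrofuran-3-yl]methyl 3,4-dimethoxybenzoate F7.
- The acetate is removed selectively in the presence of the much less electrophilic electron-rich aryl ester by mild methanolysis (Mg(OMe)2, MeOH, 0 °C).

This fallback comes back to the route at target 19.

**Further compounds**

F1 | step 6 | (2S,3Z)-5-(tert-butyldiphenylsilyloxy)-2-hydroxypent-3-enyl 3,4-dimethoxybenzoate | COc1ccc(C(=O)OC[C@@H](O)/C=C\CO[Si](c2ccccc2)(c2ccccc2)C(C)(C)C)cc1OC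
F2 | step 6 | (2S,3Z)-5-(tert-butyldiphenylsilyloxy)-2-(triethylsilyloxy)pent-3-enyl 3,4-dimethoxybenzoate | COc1ccc(C(=O)OC[C@@H](O[Si](CC)(CC)CC)/C=C\CO[Si](c2ccccc2)(c2ccccc2)C(C)(C)C)cc1OC
F3 | step 6 | (3,4-dimethoxyphenyl)[(2S,3Z)-5-(tert-butyldiphenylsilyloxy)-2-(triethylsilyloxy)pent-3-enyloxy]methyl acetate (epimers at the acetal carbon) | COc1ccc(C(OC(C)=O)OC[C@@H](O[Si](CC)(CC)CC)/C=C\CO[Si](c2ccccc2)(c2ccccc2)C(C)(C)C)cc1OC
F4 | step 9 | (2R,3R)-4-[(tert-butyldimethylsilyloxy)methylidene]-3-[(tert-butyldiphenylsilyloxy)methyl]-2-(3,4-dimethoxyphenyl)tetrahydrofuran (enol ether isomers) | CC(C)(C)[Si](c1ccccc1)(c1ccccc1)OC[C@H]2C(=CO[Si](C)(C)C(C)(C)C)CO[C@H]2c3ccc(OC)c(OC)c3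
F5 | step 9 | (2R,3R)-3-[(tert-butyldiphenylsilyloxy)methyl]-2-(3,4-dimethoxyphenyl)tetrahydrofuran-4-one | CC(C)(C)[Si](c1ccccc1)(c1ccccc1)OC[C@H]2C(=O)CO[C@H]2c3ccc(OC)c(OC)c3
F6 | step 11 | (2R,3R,4R)-2-(3,4-dimethoxyphenyl)-3-(hydroxymethyl)tetrahydrofuran-4-yl acetate | OC[C@H]2[C@@H](OC(C)=O)CO[C@H]2c3ccc(OC)c(OC)c3
F7 | step 11 | [(2R,3R,4R)-4-acetoxy-2-(3,4-dimethoxyphenyl)tetrahydrofuran-3-yl]methyl 3,4-dimethoxybenzoate | COc1ccc(C(=O)OC[C@H]2[C@@H](OC(C)=O)CO[C@H]2c3ccc(OC)c(OC)c3)cc1OC
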